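**Retrosynthetic overview**

1. Target 5 is (all-E,3S,5S,6S,3'R,6'R)-5,6-dihydro-β,ε-carotene-3,5,6,3'-tetrol, i.e. lutein 1 with two OH groups added anti across C5=C6 (5-OH cis to 3-OH, 6-OH trans). The all-E C40 skeleton and C3, C3', C6' come from 1.
2. Key disconnection, C6–OH: water opens the syn-5,6-epoxide 2 at C6 with inversion on a phenylboronic acid template, which ends as the O3–B–O5 boronate 4.
3. Oxirane C–O disconnection: 2 comes from 1 by 3-OH-directed peracid epoxidation of the tetrasubstituted β-ring alkene.
4. Ring order: both carbocycles are bought. The oxirane is formed in step 1, opened in step 2 while a temporary 1,3,2-dioxaborinane closes, and that ring is removed in step 3.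

Assumption: free crystalline lutein from marigold (bulk nutraceutical grade, recrystallised once to lower its zeaxanthin content) is taken as a cheap commercial starting material.

**Step 1**
Reactants: 1 lutein = (all-E,3R,3'R,6'R)-β,ε-carotene-3,3'-diol
Product: 2 syn-lutein 5,6-epoxide = (all-E,3S,5S,6R,3'R,6'R)-5,6-epoxy-5,6-dihydro-β,ε-carotene-3,3'-diol (oxirane O cis to 3-OH)
Conditions: mCPBA (1.0 equiv), NaHCO3 (3 equiv), CH2Cl2, −20 → 0 °C, dark, Ar
Reagents that add atoms: mCPBA (3-chloroperoxybenzoic acid), OOC(=O)c1cccc(Cl)c1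
Why: Prilezhaev epoxidation with Henbest hydroxyl direction: the peracid attacks the only tetrasubstituted, most electron-rich alkene (C5=C6) and is hydrogen-bonded by the homoallylic 3-OH onto the α face, which sets 5S and 6R (syn), and is expected to favour the syn isomer only moderately; the minor anti isomer is removed on Et3N-deactivated silica or carried on, since it cannot engage the boron template of step 2.

**Step 2**
Reactants: 2 syn-lutein 5,6-epoxide
Product: 4 3,5-O-(phenylboranediyl)-(all-E,3S,5S,6S,3'R,6'R)-5,6-dihydro-β,ε-carotene-3,5,6,3'-tetrol (2-phenyl-1,3,2-dioxaborinane bridging O3/O5; 6-OH and 3'-OH free), via epoxy hemiboronate 3 (not isolated)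
Conditions: PhB(OH)2 (1.2 equiv), H2O (5 equiv), 2,6-lutidine (0.2 equiv), THF, 0 → 23 °C, dark, Ar
Reagents that add atoms: phenylboronic acid, OB(O)c1ccccc1; water, O
Why: Proposed new method: boronic-acid-templated anti-hydrolysis of a cis-β-hydroxy epoxide. The 3-OH condenses with PhB(OH)2 to hemiester 3, whose boron can reach only the cis oxirane oxygen (six-membered O3–B–O chelate on the α face) and, as a mild substrate-bound Lewis acid, loosens the C6–O bond, which ionises far more easily than C5–O because C6 ends the polyene π system. Water then attacks C6 from the β face, the only face not covered by the chelate, in a loose SN2-like trans-diaxial opening (inversion, sets 6S; C5 keeps 5S), while O5 is caught as a B–O ester oxygen of the closing dioxaborinane and so cannot close onto C8 to give the usual furanoid 5,8-epoxide. 2,6-Lutidine suppresses free-proton SN1 pathways, and the anti isomer of 2 cannot chelate and stays behind. The closest known reaction types are chelation-controlled Lewis-acid openings of epoxy alcohols (Ti(O-i-Pr)4- or boron-assisted) and borinic-acid-catalysed openings of 3,4-epoxy alcohols, neither shown with water on a tetrasubstituted polyenyl epoxide or with capture of the product as a 1,3-diol boronate.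

**Step 3**
Reactants: 4 3,5-O-(phenylboranediyl) tetrol
Product: 5 (all-E,3S,5S,6S,3'R,6'R)-5,6-dihydro-β,ε-carotene-3,5,6,3'-tetrol
Conditions: HN(CH2CH2OH)2 (diethanolamine, 3 equiv), THF/Et2O 1:3, 23 °C, dark, Ar
Reagents that add atoms: none
Why: Boronate transesterification: diethanolamine takes the boron as the N→B-stabilised, poorly soluble 2-phenyl-1,3,6,2-dioxazaborocane (the syn-axial C1 methyl makes the bicyclic boronate 4 comparatively easy to exchange) and frees the 3,5-diol under non-acidic, non-oxidising conditions that leave the acid-labile tertiary polyenyl carbinol at C6, the allylic 3'-OH, the all-E chain and every stereocentre untouched.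

**Compound list**

1 | lutein, (all-E,3R,3'R,6'R)-β,ε-carotene-3,3'-diol | CC1=C[C@H](O)CC(C)(C)[C@H]1/C=C/C(C)=C/C=C/C(C)=C/C=C/C=C(C)/C=C/C=C(C)/C=C/C1=C(C)C[C@@H](O)CC1(C)C | starting material

2 | syn-lutein 5,6-epoxide, (all-E,3S,5S,6R,3'R,6'R)-5,6-epoxy-5,6-dihydro-β,ε-carotene-3,3'-diol | CC1=C[C@H](O)CC(C)(C)[C@H]1/C=C/C(C)=C/C=C/C(C)=C/C=C/C=C(C)/C=C/C=C(C)/C=C/[C@]12O[C@@]1(C)C[C@@H](O)CC2(C)C | intermediate

3 | epoxy hemiboronate, 3-O-[hydroxy(phenyl)boranyl] derivative of 2 (boron chelated by the cis oxirane oxygen) | CC1=C[C@H](O)CC(C)(C)[C@H]1/C=C/C(C)=C/C=C/C(C)=C/C=C/C=C(C)/C=C/C=C(C)/C=C/[C@]12O[C@@]1(C)C[C@@H](OB(O)c3ccccc3)CC2(C)C | intermediate (not isolated)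

4 | 3,5-O-(phenylboranediyl)-(all-E,3S,5S,6S,3'R,6'R)-5,6-dihydro-β,ε-carotene-3,5,6,3'-tetrol | CC1=C[C@H](O)CC(C)(C)[C@H]1/C=C/C(C)=C/C=C/C(C)=C/C=C/C=C(C)/C=C/C=C(C)/C=C/[C@]1(O)C(C)(C)C[C@H](O2)C[C@]1(C)OB2c3ccccc3 | intermediate

5 | (all-E,3S,5S,6S,3'R,6'R)-5,6-dihydro-β,ε-carotene-3,5,6,3'-tetrol | CC1=C[C@H](O)CC(C)(C)[C@H]1/C=C/C(C)=C/C=C/C(C)=C/C=C/C=C(C)/C=C/C=C(C)/C=C/[C@]1(O)C(C)(C)C[C@H](O)C[C@]1(C)O | target

**Totals**

Total step count: 3. Longest linear sequence: 3 steps (1 → 2 → 4 → 5).

**Steps most likely to fail**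

Step 2 (the proposed new step). The risks are delivery of the boron-bound OH to C6 with retention, escape to the furanoid 5,8-epoxide, or no activation at all. The fallback sets out from 2 and comes back at 5, replacing steps 2 and 3. It drops the template and uses the classical specific-acid hydrolysis known for carotenoid 5,6-epoxides: 0.01 M H2SO4 in THF/H2O 4:1 at 0 °C, quenched with NaHCO3 at partial conversion. The free polyenyl cation is trapped by water at C6, and the (6S) tetrol 5 is separated by chromatography on deactivated silica and HPLC from its C6 epimer and the furanoid by-products. Unreacted 2 is recycled. The yield is low but the chemistry is established, and no new compound arises (F0).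

Step 1. The risks are that the syn/anti ratio, expected to be only moderate, turns out poor, or that the ε-ring alkene is attacked. The fallback sets out from 1 and comes back at 2, replacing peracid direction by vanadium-directed epoxidation after masking the allylic alcohol as its ketone.
- MnO2 in EtOAc at 23 °C oxidises only the allylic 3'-OH to (all-E,3R,6'R)-3-hydroxy-β,ε-caroten-3'-one F1.
- VO(acac)2 (5 mol %) and t-BuOOH in toluene at 0 °C, now directed only by the homoallylic 3-OH and blind to the enone, give the syn-epoxy ketone (all-E,3S,5S,6R,6'R)-5,6-epoxy-3-hydroxy-5,6-dihydro-β,ε-caroten-3'-one F2.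
- 1,2-Reduction with i-Bu2AlH in THF at −78 °C returns 2 together with its 3'-epimer, (all-E,3S,5S,6R,3'S,6'R)-5,6-epoxy-5,6-dihydro-β,ε-carotene-3,3'-diol F3. F3 is separated and re-oxidised with MnO2 to F2 for recycling.

Step 3. The risk is that the bicyclic boronate resists exchange or that 5 co-precipitates with the boron adduct. The fallback sets out from 4 and comes back at 5. It cleaves the B–C bond instead of exchanging the B–O bonds: oxidative deboronation with NaBO3·4H2O in THF/H2O at 0 °C (or H2O2 with NaHCO3) turns the arylboronate into a borate that hydrolyses at once to 5. No new compound arises (F0).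

**Further compounds**

F1 | step 1 | (all-E,3R,6'R)-3-hydroxy-β,ε-caroten-3'-one | CC1=CC(=O)CC(C)(C)[C@H]1/C=C/C(C)=C/C=C/C(C)=C/C=C/C=C(C)/C=C/C=C(C)/C=C/C1=C(C)C[C@@H](O)CC1(C)C
F2 | step 1 | (all-E,3S,5S,6R,6'R)-5,6-epoxy-3-hydroxy-5,6-dihydro-β,ε-caroten-3'-one | CC1=CC(=O)CC(C)(C)[C@H]1/C=C/C(C)=C/C=C/C(C)=C/C=C/C=C(C)/C=C/C=C(C)/C=C/[C@]12O[C@@]1(C)C[C@@H](O)CC2(C)C
F3 | step 1 | (all-E,3S,5S,6R,3'S,6'R)-5,6-epoxy-5,6-dihydro-β,ε-carotene-3,3'-diol | CC1=C[C@@H](O)CC(C)(C)[C@H]1/C=C/C(C)=C/C=C/C(C)=C/C=C/C=C(C)/C=C/C=C(C)/C=C/[C@]12O[C@@]1(C)C[C@@H](O)CC2(C)C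
F0 | step 2 | none | none
F0 | step 3 | none | none
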